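The route rests on cutting the hindered biaryl bonds E–F and G–H. In rings E and G the C4 hydroxyl (para to ether carbon C1) adjoins biaryl carbon C5. Rings F and H carry a hydroxyl ortho to that bond, so a carboxyl carbon in place of the C4 oxygen can tie each ring pair as an aryl ester. The precursor is the ring D–E–G triaryl diether whose inner rings each bear bromine at C5 next to a 3,5-dimethoxyphenyl ester at C4. One palladium-catalysed double C–H arylation forges both axes and closes two lactone rings. Baeyer–Villiger oxidation later exchanges each bridge carbon for oxygen.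

Key step: step 7

Ring letters (SMILES order): A = terminal 3,5-dihydroxyphenyl; B, C, D = ether-linked chain; E–F and G–H = biaryl arms on D; I–J = biaryl arm on B. In each inner ring C1 is the ether carbon, C4 the carbon para to it and C5 the biaryl carbon.

Assumption: species that exist only until aqueous work-up (phenoxide salts, aluminium hemiacetals, aryl borates, organopalladium and organocopper species) are not counted as compounds; the target has only symmetric outer rings and therefore holds no stereocentre and no stereogenic axis.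

**Route**

Step 1
Reactants: 1 methyl syringate (methyl 4-hydroxy-3,5-dimethoxybenzoate)
Product: 2 methyl 2-bromo-4-hydroxy-3,5-dimethoxybenzoate (methyl 2-bromosyringate)
Conditions: NBS (1.0 equiv), CHCl3, 0 °C to rt
Reagents that add atoms: N-bromosuccinimide, O=C1CCC(=O)N1Br
Why: Electrophilic aromatic bromination: the positions ortho and para to the phenol are occupied, so bromine can only enter one of the two equivalent free carbons (each ortho to one methoxy group and para to the other), and the ester plus the first bromine should hold the reaction at the monobromide with one equivalent of NBS.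

Step 2
Reactants: 2 methyl 2-bromosyringate (2.2 equiv); 3 2,6-difluoro-4-methoxybenzaldehyde
Product: 5 dimethyl 4,4'-[(2-formyl-5-methoxy-1,3-phenylene)bis(oxy)]bis(2-bromo-3,5-dimethoxybenzoate), via monoether fluoride 4 (not isolated)
Conditions: K2CO3, DMSO, 110 °C, Ar
Reagents that add atoms: none
Why: Twofold nucleophilic aromatic substitution (SNAr): both C–F bonds are ortho to the formyl group that stabilises the Meisenheimer adducts, fluoride is the best leaving group on offer, and the C–Br bonds of 2, activated only by an ester, should not compete.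

Step 3
Reactants: 5 ring D–E–G trimer aldehyde
Product: 7 dimethyl 4,4'-[(2-hydroxy-5-methoxy-1,3-phenylene)bis(oxy)]bis(2-bromo-3,5-dimethoxybenzoate), via aryl formate 6 (not isolated)
Conditions: mCPBA, CH2Cl2, 0 °C to rt; then K2CO3 (cat.), MeOH, 0 °C
Reagents that add atoms: 3-chloroperoxybenzoic acid, OOC(=O)c1cccc(Cl)c1
Why: Baeyer–Villiger oxidation of an electron-rich benzaldehyde and methanolysis of the formate (the peracid form of the Dakin reaction, chosen because no free ortho or para hydroxyl is present): the ring with two ortho aryloxy groups and a para methoxy group migrates in preference to hydride, and methanolysis leaves the methyl esters as they are.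

Step 4
Reactants: 7 ring D phenol diester
Product: 8 dimethyl 4,4'-{[2-(benzyloxy)-5-methoxy-1,3-phenylene]bis(oxy)}bis(2-bromo-3,5-dimethoxybenzoate)
Conditions: BnBr, K2CO3, DMF, rt
Reagents that add atoms: benzyl bromide, BrCc1ccccc1
Why: Williamson ether synthesis: the phenoxide of 7 is the only nucleophile, and at room temperature it should be alkylated long before a Smiles-type aryl shift onto the ester-activated inner rings could begin.

Step 5
Reactants: 8 benzyl ether diester
Product: 9 4,4'-{[2-(benzyloxy)-5-methoxy-1,3-phenylene]bis(oxy)}bis(2-bromo-3,5-dimethoxybenzoic acid)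
Conditions: LiOH, THF/MeOH/H2O, 50 °C; then aq HCl
Reagents that add atoms: lithium hydroxide, [Li+].[OH-]
Why: Saponification by acyl–oxygen cleavage: methyl benzoates with a single ortho substituent hydrolyse under mild conditions that leave aryl bromides, the benzyl ether and the diaryl ethers alone.

Step 6
Reactants: 9 diacid; 10 3,5-dimethoxyphenol (2.2 equiv)
Product: 11 bis(3,5-dimethoxyphenyl) 4,4'-{[2-(benzyloxy)-5-methoxy-1,3-phenylene]bis(oxy)}bis(2-bromo-3,5-dimethoxybenzoate)
Conditions: DCC, DMAP (cat.), CH2Cl2, rt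
Reagents that add atoms: none
Why: Steglich esterification: DMAP carries the acyl group from the O-acylisourea to the phenol, a standard way to aryl 2-bromobenzoates, and no other acid or nucleophile is present.

Step 7
Reactants: 11 dibromo bis(3,5-dimethoxyphenyl) ester
Product: 13 9,9'-{[2-(benzyloxy)-5-methoxy-1,3-phenylene]bis(oxy)}bis(1,3,8,10-tetramethoxy-6H-benzo[c]chromen-6-one), via monolactone bromide 12 (not isolated)
Conditions: Pd(OAc)2 (20 mol %), PPh3 (40 mol %), NaOAc (5 equiv), DMA, 130 °C, Ar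
Reagents that add atoms: none
Why: Zerovalent palladium, formed in situ from Pd(OAc)2 and PPh3, inserts into the C5–Br bond of ring E (then of ring G); acetate replaces bromide on the divalent arylpalladium species and removes the proton ortho to the ester oxygen of the 3,5-dimethoxyphenyl ring in a concerted metalation–deprotonation, and reductive elimination from the seven-membered palladacycle gives the biaryl bond. The closest known reaction type is the intramolecular direct arylation of aryl 2-bromobenzoates to benzo[c]chromen-6-ones (the lactone method for hindered biaryls), here run twice in one molecule by way of 12. Each new ring is a six-membered lactone closed by C–C bond formation between C5 of the inner ring and the ortho carbon of the outer ring, the tether C4–C(=O)–O–C(aryl) being already in place. No stereocentre is formed, and the twisted lactone axes invert freely and lose all stereochemical meaning once rings F and H become symmetric in step 9. The step needs site selectivity on the outer ring and freedom from intermolecular coupling: the tether reaches only the two equivalent carbons ortho to the ester oxygen, never the carbon between the two methoxy groups, and it makes the union of two doubly ortho-substituted carbons intramolecular. Benzyl, methyl and diaryl ethers are inert here, and NaOAc is too weak a base to cleave the aryl esters at a competitive rate.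

Step 8
Reactants: 13 bis-lactone
Product: 14 9,9'-{[2-(benzyloxy)-5-methoxy-1,3-phenylene]bis(oxy)}bis(1,3,8,10-tetramethoxy-6H-benzo[c]chromen-6-ol) (labile lactol epimers)
Conditions: i-Bu2AlH (2.4 equiv), CH2Cl2, −78 °C; aq potassium sodium tartrate
Reagents that add atoms: none
Why: Partial lactone reduction with i-Bu2AlH: at −78 °C the aluminium hemiacetal from one hydride transfer should persist until the quench, as established for biaryl-bridging benzo[c]chromen-6-ones, the ethers are untouched, and the lactol carbons equilibrate by ring–chain tautomerism so their configuration is of no account.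

Step 9
Reactants: 14 bis-lactol
Product: 15 5,5'-{[2-(benzyloxy)-5-methoxy-1,3-phenylene]bis(oxy)}bis(2',4,4',6,6'-pentamethoxybiphenyl-2-carbaldehyde)
Conditions: MeI, K2CO3, DMF, rt
Reagents that add atoms: iodomethane, CI
Why: Williamson O-methylation under ring–chain tautomerism: base opens each lactol to the phenoxide–aldehyde form, only the phenoxide is alkylated, and this frees the formyl groups and turns rings F and H into symmetric 2,4,6-trimethoxyphenyl groups.

Step 10
Reactants: 15 dialdehyde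
Product: 17 5,5'-{[2-(benzyloxy)-5-methoxy-1,3-phenylene]bis(oxy)}bis(2',4,4',6,6'-pentamethoxybiphenyl-2-ol), via bis(formate) 16 (not isolated)
Conditions: mCPBA (3 equiv), CH2Cl2, 0 °C to rt; then K2CO3 (cat.), MeOH, 0 °C
Reagents that add atoms: 3-chloroperoxybenzoic acid, OOC(=O)c1cccc(Cl)c1
Why: Baeyer–Villiger (Dakin-type) oxidation, known for 3,4,5-trialkoxybenzaldehydes: each migrating inner ring has the aryloxy oxygen para to the formyl carbon and a bulky ortho aryl group, both of which favour aryl over hydride migration in the Criegee adduct, so the bridge carbon leaves as formate and C4 gains its oxygen.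

Step 11
Reactants: 17 bis-phenol
Product: 18 2-(benzyloxy)-5-methoxy-1,3-bis[(2,2',4,4',6,6'-hexamethoxybiphenyl-3-yl)oxy]benzene
Conditions: MeI, K2CO3, DMF, rt
Reagents that add atoms: iodomethane, CI
Why: Williamson methylation caps the two new C4 phenols, so that the ring D phenol freed in the next step is the only nucleophilic oxygen in the later ether couplings.

Step 12
Reactants: 18 benzyl ether
Product: 19 4-methoxy-2,6-bis[(2,2',4,4',6,6'-hexamethoxybiphenyl-3-yl)oxy]phenol
Conditions: H2 (1 atm), Pd/C, EtOAc/MeOH, rt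
Reagents that add atoms: none
Why: Catalytic hydrogenolysis of a benzyl aryl ether, placed after both bromines and all carbonyl groups are gone so that nothing else in the molecule is reducible.

Step 13
Reactants: 19 ring D phenol; 20 4-fluoro-2,6-dimethoxybenzaldehyde (1.5 equiv)
Product: 21 4-{4-methoxy-2,6-bis[(2,2',4,4',6,6'-hexamethoxybiphenyl-3-yl)oxy]phenoxy}-2,6-dimethoxybenzaldehyde
Conditions: Cs2CO3, DMSO, 110 °C, Ar
Reagents that add atoms: none
Why: SNAr on a 4-fluorobenzaldehyde: fluorine is para to the formyl group and unhindered, the two methoxy groups are meta to the carbon attacked and do not feed electrons into it, and the electron-rich arms of 19 rule out a Smiles shift of the caesium phenoxide.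

Step 14
Reactants: 21 ring C aldehyde
Product: 23 4-{4-methoxy-2,6-bis[(2,2',4,4',6,6'-hexamethoxybiphenyl-3-yl)oxy]phenoxy}-2,6-dimethoxyphenol, via aryl formate 22 (not isolated)
Conditions: mCPBA, CH2Cl2, 0 °C; then K2CO3 (cat.), MeOH, 0 °C
Reagents that add atoms: 3-chloroperoxybenzoic acid, OOC(=O)c1cccc(Cl)c1
Why: Baeyer–Villiger (Dakin-type) oxidation of a 2,4,6-trioxygenated benzaldehyde, the most favourable substitution pattern for aryl migration, run cold so that the other electron-rich rings are not attacked.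

Step 15
Reactants: 24 2-iodo-1,3,5-trimethoxybenzene (two molecules)
Product: 25 2,2',4,4',6,6'-hexamethoxybiphenyl
Conditions: activated Cu powder, DMF, reflux
Reagents that add atoms: none
Why: Classical Ullmann biaryl homocoupling, long used for 2,6-dialkoxyiodoarenes: an arylcopper species from one iodide couples with a second iodide, and homocoupling makes cross-selectivity irrelevant.

Step 16
Reactants: 25 hexamethoxybiphenyl
Product: 27 2,2',4,4',6,6'-hexamethoxybiphenyl-3-carbaldehyde, via iminium chloride 26 (not isolated)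
Conditions: POCl3 (1.0 equiv), DMF, 0 °C to rt; then aq NaOH
Reagents that add atoms: N,N-dimethylformamide, CN(C)C=O; water, O
Why: Vilsmeier–Haack formylation: the four free positions of 25 are equivalent and each lies between two methoxy groups as in 1,3,5-trimethoxybenzene, while one equivalent of reagent and the positive charge of 26 should restrain a second attack, unchanged 25 being recycled.

Step 17
Reactants: 27 biphenyl aldehyde
Product: 29 2,2',4,4',6,6'-hexamethoxybiphenyl-3-ol, via aryl formate 28 (not isolated)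
Conditions: mCPBA, CH2Cl2, 0 °C; then K2CO3 (cat.), MeOH, 0 °C
Reagents that add atoms: 3-chloroperoxybenzoic acid, OOC(=O)c1cccc(Cl)c1
Why: Baeyer–Villiger (Dakin-type) oxidation: the formyl group has methoxy groups at both ortho positions and at the para position, so aryl migration is strongly favoured.

Step 18
Reactants: 29 biphenylol; 3 2,6-difluoro-4-methoxybenzaldehyde (3 equiv)
Product: 30 2-fluoro-6-[(2,2',4,4',6,6'-hexamethoxybiphenyl-3-yl)oxy]-4-methoxybenzaldehyde
Conditions: K2CO3, DMSO, 80 °C, Ar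
Reagents that add atoms: none
Why: SNAr held at the first displacement: the difluoride is in excess, the temperature is lower than in step 2, and the aryloxy donor introduced first deactivates the remaining C–F bond.

Step 19
Reactants: 23 ring C phenol; 30 fluoro aldehyde carrying arm I–J (1.2 equiv)
Product: 31 2-[(2,2',4,4',6,6'-hexamethoxybiphenyl-3-yl)oxy]-4-methoxy-6-(4-{4-methoxy-2,6-bis[(2,2',4,4',6,6'-hexamethoxybiphenyl-3-yl)oxy]phenoxy}-2,6-dimethoxyphenoxy)benzaldehyde
Conditions: Cs2CO3, DMSO, 110 °C, Ar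
Reagents that add atoms: none
Why: SNAr of the same kind as the second displacement in step 2: the electron-rich 2,6-dimethoxyphenoxide of 23 attacks the C–F carbon ortho to the formyl group, and fluoride leaves far faster than aryloxide, so the ether to arm I–J stays in place.

Step 20
Reactants: 31 ring B aldehyde
Product: 33 the phenol with hydroxyl in place of the formyl group of 31, via aryl formate 32 (not isolated)
Conditions: mCPBA, CH2Cl2, 0 °C to rt; then K2CO3 (cat.), MeOH, 0 °C
Reagents that add atoms: 3-chloroperoxybenzoic acid, OOC(=O)c1cccc(Cl)c1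
Why: Baeyer–Villiger (Dakin-type) oxidation on the same 2,6-bis(aryloxy)-4-methoxybenzaldehyde pattern that is oxidised in step 3.

Step 21
Reactants: 33 ring B phenol; 34 1-iodo-3,5-dimethoxybenzene (3 equiv)
Product: 35 tetracosa-O-methyl ether of the target
Conditions: CuI (20 mol %), picolinic acid (40 mol %), K3PO4, DMSO, 90 °C, Ar
Reagents that add atoms: none
Why: Copper-catalysed Ullmann diaryl ether synthesis with a picolinate ligand, a variant suited to 2,6-disubstituted phenols: the hindrance lies only on the phenoxide side because 34 has two free ortho positions, and nothing else in 33 reacts with the catalyst.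

Step 22
Reactants: 35 tetracosamethyl ether
Product: 36 CNP0294555.0
Conditions: BBr3 (ca. 2 equiv per OMe), CH2Cl2, −78 °C to rt; then MeOH/H2O, Ar
Reagents that add atoms: none
Why: Lewis acid ether cleavage: BBr3 binds each methoxy oxygen and bromide attacks the methyl carbon by SN2, whereas diaryl ether and biaryl bonds offer no sp3 carbon and remain, and hydrolysis of the aryl borates frees all 24 hydroxyl groups.

**Compound list**

1 | methyl syringate (methyl 4-hydroxy-3,5-dimethoxybenzoate) | COC(=O)c1cc(OC)c(O)c(OC)c1 | starting material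
2 | methyl 2-bromo-4-hydroxy-3,5-dimethoxybenzoate | COC(=O)c1cc(OC)c(O)c(OC)c1Br | intermediate
3 | 2,6-difluoro-4-methoxybenzaldehyde | COc1cc(F)c(C=O)c(F)c1 | starting material
4 | methyl 2-bromo-4-(3-fluoro-2-formyl-5-methoxyphenoxy)-3,5-dimethoxybenzoate | COc1cc(F)c(C=O)c(Oc2c(OC)cc(C(=O)OC)c(Br)c2OC)c1 | intermediate (not isolated)
5 | dimethyl 4,4'-[(2-formyl-5-methoxy-1,3-phenylene)bis(oxy)]bis(2-bromo-3,5-dimethoxybenzoate) | COc1cc(Oc2c(OC)cc(C(=O)OC)c(Br)c2OC)c(C=O)c(Oc2c(OC)cc(C(=O)OC)c(Br)c2OC)c1 | intermediate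
6 | dimethyl 4,4'-{[2-(formyloxy)-5-methoxy-1,3-phenylene]bis(oxy)}bis(2-bromo-3,5-dimethoxybenzoate) | COc1cc(Oc2c(OC)cc(C(=O)OC)c(Br)c2OC)c(OC=O)c(Oc2c(OC)cc(C(=O)OC)c(Br)c2OC)c1 | intermediate (not isolated)
7 | dimethyl 4,4'-[(2-hydroxy-5-methoxy-1,3-phenylene)bis(oxy)]bis(2-bromo-3,5-dimethoxybenzoate) | COc1cc(Oc2c(OC)cc(C(=O)OC)c(Br)c2OC)c(O)c(Oc2c(OC)cc(C(=O)OC)c(Br)c2OC)c1 | intermediate
8 | dimethyl 4,4'-{[2-(benzyloxy)-5-methoxy-1,3-phenylene]bis(oxy)}bis(2-bromo-3,5-dimethoxybenzoate) | COc1cc(Oc2c(OC)cc(C(=O)OC)c(Br)c2OC)c(OCc2ccccc2)c(Oc2c(OC)cc(C(=O)OC)c(Br)c2OC)c1 | intermediate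
9 | 4,4'-{[2-(benzyloxy)-5-methoxy-1,3-phenylene]bis(oxy)}bis(2-bromo-3,5-dimethoxybenzoic acid) | COc1cc(Oc2c(OC)cc(C(=O)O)c(Br)c2OC)c(OCc2ccccc2)c(Oc2c(OC)cc(C(=O)O)c(Br)c2OC)c1 | intermediate
10 | 3,5-dimethoxyphenol | COc1cc(O)cc(OC)c1 | starting material
11 | bis(3,5-dimethoxyphenyl) 4,4'-{[2-(benzyloxy)-5-methoxy-1,3-phenylene]bis(oxy)}bis(2-bromo-3,5-dimethoxybenzoate) | COc1cc(Oc2c(OC)cc(C(=O)Oc3cc(OC)cc(OC)c3)c(Br)c2OC)c(OCc2ccccc2)c(Oc2c(OC)cc(C(=O)Oc3cc(OC)cc(OC)c3)c(Br)c2OC)c1 | intermediate (key-step precursor)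
12 | 3,5-dimethoxyphenyl 4-{2-(benzyloxy)-5-methoxy-3-[(1,3,8,10-tetramethoxy-6-oxo-6H-benzo[c]chromen-9-yl)oxy]phenoxy}-2-bromo-3,5-dimethoxybenzoate | COc1cc(Oc2c(OC)cc3C(=O)Oc4cc(OC)cc(OC)c4-c3c2OC)c(OCc2ccccc2)c(Oc2c(OC)cc(C(=O)Oc3cc(OC)cc(OC)c3)c(Br)c2OC)c1 | intermediate (not isolated)
13 | 9,9'-{[2-(benzyloxy)-5-methoxy-1,3-phenylene]bis(oxy)}bis(1,3,8,10-tetramethoxy-6H-benzo[c]chromen-6-one) | COc1cc(Oc2c(OC)cc3C(=O)Oc4cc(OC)cc(OC)c4-c3c2OC)c(OCc2ccccc2)c(Oc2c(OC)cc3C(=O)Oc4cc(OC)cc(OC)c4-c3c2OC)c1 | intermediate (key-step product)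
14 | 9,9'-{[2-(benzyloxy)-5-methoxy-1,3-phenylene]bis(oxy)}bis(1,3,8,10-tetramethoxy-6H-benzo[c]chromen-6-ol), lactol carbons labile and undefined | COc1cc(Oc2c(OC)cc3C(O)Oc4cc(OC)cc(OC)c4-c3c2OC)c(OCc2ccccc2)c(Oc2c(OC)cc3C(O)Oc4cc(OC)cc(OC)c4-c3c2OC)c1 | intermediate
15 | 5,5'-{[2-(benzyloxy)-5-methoxy-1,3-phenylene]bis(oxy)}bis(2',4,4',6,6'-pentamethoxybiphenyl-2-carbaldehyde) | COc1cc(Oc2c(OC)cc(C=O)c(-c3c(OC)cc(OC)cc3OC)c2OC)c(OCc2ccccc2)c(Oc2c(OC)cc(C=O)c(-c3c(OC)cc(OC)cc3OC)c2OC)c1 | intermediate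
16 | diformate of 17 (formyloxy at C4 of rings E and G) | COc1cc(Oc2c(OC)cc(OC=O)c(-c3c(OC)cc(OC)cc3OC)c2OC)c(OCc2ccccc2)c(Oc2c(OC)cc(OC=O)c(-c3c(OC)cc(OC)cc3OC)c2OC)c1 | intermediate (not isolated)
17 | 5,5'-{[2-(benzyloxy)-5-methoxy-1,3-phenylene]bis(oxy)}bis(2',4,4',6,6'-pentamethoxybiphenyl-2-ol) | COc1cc(Oc2c(OC)cc(O)c(-c3c(OC)cc(OC)cc3OC)c2OC)c(OCc2ccccc2)c(Oc2c(OC)cc(O)c(-c3c(OC)cc(OC)cc3OC)c2OC)c1 | intermediate
18 | 2-(benzyloxy)-5-methoxy-1,3-bis[(2,2',4,4',6,6'-hexamethoxybiphenyl-3-yl)oxy]benzene | COc1cc(Oc2c(OC)cc(OC)c(-c3c(OC)cc(OC)cc3OC)c2OC)c(OCc2ccccc2)c(Oc2c(OC)cc(OC)c(-c3c(OC)cc(OC)cc3OC)c2OC)c1 | intermediate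
19 | 4-methoxy-2,6-bis[(2,2',4,4',6,6'-hexamethoxybiphenyl-3-yl)oxy]phenol | COc1cc(Oc2c(OC)cc(OC)c(-c3c(OC)cc(OC)cc3OC)c2OC)c(O)c(Oc2c(OC)cc(OC)c(-c3c(OC)cc(OC)cc3OC)c2OC)c1 | intermediate
20 | 4-fluoro-2,6-dimethoxybenzaldehyde | COc1cc(F)cc(OC)c1C=O | starting material
21 | 4-{4-methoxy-2,6-bis[(2,2',4,4',6,6'-hexamethoxybiphenyl-3-yl)oxy]phenoxy}-2,6-dimethoxybenzaldehyde | COc1cc(Oc2c(OC)cc(OC)c(-c3c(OC)cc(OC)cc3OC)c2OC)c(Oc2cc(OC)c(C=O)c(OC)c2)c(Oc2c(OC)cc(OC)c(-c3c(OC)cc(OC)cc3OC)c2OC)c1 | intermediate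
22 | formate ester of 23 | COc1cc(Oc2c(OC)cc(OC)c(-c3c(OC)cc(OC)cc3OC)c2OC)c(Oc2cc(OC)c(OC=O)c(OC)c2)c(Oc2c(OC)cc(OC)c(-c3c(OC)cc(OC)cc3OC)c2OC)c1 | intermediate (not isolated)
23 | 4-{4-methoxy-2,6-bis[(2,2',4,4',6,6'-hexamethoxybiphenyl-3-yl)oxy]phenoxy}-2,6-dimethoxyphenol | COc1cc(Oc2c(OC)cc(OC)c(-c3c(OC)cc(OC)cc3OC)c2OC)c(Oc2cc(OC)c(O)c(OC)c2)c(Oc2c(OC)cc(OC)c(-c3c(OC)cc(OC)cc3OC)c2OC)c1 | intermediate
24 | 2-iodo-1,3,5-trimethoxybenzene | COc1cc(OC)c(I)c(OC)c1 | starting material
25 | 2,2',4,4',6,6'-hexamethoxybiphenyl | COc1cc(OC)c(-c2c(OC)cc(OC)cc2OC)c(OC)c1 | intermediate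
26 | N-[(2,2',4,4',6,6'-hexamethoxybiphenyl-3-yl)methylidene]-N-methylmethanaminium chloride | C[N+](C)=Cc1c(OC)cc(OC)c(-c2c(OC)cc(OC)cc2OC)c1OC.[Cl-] | intermediate (not isolated)
27 | 2,2',4,4',6,6'-hexamethoxybiphenyl-3-carbaldehyde | O=Cc1c(OC)cc(OC)c(-c2c(OC)cc(OC)cc2OC)c1OC | intermediate
28 | 2,2',4,4',6,6'-hexamethoxybiphenyl-3-yl formate | O=COc1c(OC)cc(OC)c(-c2c(OC)cc(OC)cc2OC)c1OC | intermediate (not isolated)
29 | 2,2',4,4',6,6'-hexamethoxybiphenyl-3-ol | Oc1c(OC)cc(OC)c(-c2c(OC)cc(OC)cc2OC)c1OC | intermediate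
30 | 2-fluoro-6-[(2,2',4,4',6,6'-hexamethoxybiphenyl-3-yl)oxy]-4-methoxybenzaldehyde | COc1cc(F)c(C=O)c(Oc2c(OC)cc(OC)c(-c3c(OC)cc(OC)cc3OC)c2OC)c1 | intermediate
31 | ring B aldehyde: 4-methoxybenzaldehyde bearing at C2 the oxygen of arm I–J and at C6 the phenoxy oxygen of 23 | O=Cc1c(Oc2c(OC)cc(Oc3c(Oc4c(OC)cc(OC)c(-c5c(OC)cc(OC)cc5OC)c4OC)cc(OC)cc3Oc3c(OC)cc(OC)c(-c4c(OC)cc(OC)cc4OC)c3OC)cc2OC)cc(OC)cc1Oc1c(OC)cc(OC)c(-c2c(OC)cc(OC)cc2OC)c1OC | intermediate
32 | formate ester of 33 | O=COc1c(Oc2c(OC)cc(Oc3c(Oc4c(OC)cc(OC)c(-c5c(OC)cc(OC)cc5OC)c4OC)cc(OC)cc3Oc3c(OC)cc(OC)c(-c4c(OC)cc(OC)cc4OC)c3OC)cc2OC)cc(OC)cc1Oc1c(OC)cc(OC)c(-c2c(OC)cc(OC)cc2OC)c1OC | intermediate (not isolated)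
33 | ring B phenol (hydroxyl in place of the formyl group of 31) | Oc1c(Oc2c(OC)cc(Oc3c(Oc4c(OC)cc(OC)c(-c5c(OC)cc(OC)cc5OC)c4OC)cc(OC)cc3Oc3c(OC)cc(OC)c(-c4c(OC)cc(OC)cc4OC)c3OC)cc2OC)cc(OC)cc1Oc1c(OC)cc(OC)c(-c2c(OC)cc(OC)cc2OC)c1OC | intermediate
34 | 1-iodo-3,5-dimethoxybenzene | COc1cc(I)cc(OC)c1 | starting material
35 | tetracosa-O-methyl ether of the target (all 24 hydroxyls as OMe) | COc1cc(OC)cc(Oc2c(Oc3c(OC)cc(Oc4c(Oc5c(OC)cc(OC)c(-c6c(OC)cc(OC)cc6OC)c5OC)cc(OC)cc4Oc4c(OC)cc(OC)c(-c5c(OC)cc(OC)cc5OC)c4OC)cc3OC)cc(OC)cc2Oc2c(OC)cc(OC)c(-c3c(OC)cc(OC)cc3OC)c2OC)c1 | intermediate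
36 | CNP0294555.0 | Oc1cc(O)cc(Oc2c(Oc3c(O)cc(Oc4c(Oc5c(O)cc(O)c(-c6c(O)cc(O)cc6O)c5O)cc(O)cc4Oc4c(O)cc(O)c(-c5c(O)cc(O)cc5O)c4O)cc3O)cc(O)cc2Oc2c(O)cc(O)c(-c3c(O)cc(O)cc3O)c2O)c1 | target

**Step count**

Total step count: 22.
Longest linear sequence: 18 steps (steps 1–14, then 19–22). The branch to arm I–J (steps 15–18) joins in step 19.

**Steps most likely to fail**

Step 7.
- What may go wrong: hydrodebromination of one or both C–Br bonds, palladation of the neighbouring methoxy C–H bond, or slow acetate-induced loss of the aryl ester before the second, more crowded cyclisation is complete.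
- Fallback: make the biaryl bond before the ether bonds.
- It sets out from phenol 29 (steps 15–17) and difluoride 3.
- Double SNAr (2.2 equiv of 29, Cs2CO3, DMSO, 110 °C, passing through 30) should give 4-methoxy-2,6-bis[(2,2',4,4',6,6'-hexamethoxybiphenyl-3-yl)oxy]benzaldehyde F1.
- mCPBA in CH2Cl2 converts this into 4-methoxy-2,6-bis[(2,2',4,4',6,6'-hexamethoxybiphenyl-3-yl)oxy]phenyl formate F2.
- Catalytic K2CO3 in MeOH then frees the phenol, and the route is rejoined at 19.

Step 21.
- What may go wrong: slow binding of the phenoxide to copper, because its oxygen is shielded by two ortho aryloxy groups, so that reduction of the iodide takes over.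
- Fallback: replace the metal-catalysed coupling by the SNAr chemistry already used in steps 13 and 19.
- From 33, reaction with aldehyde 20 (Cs2CO3, DMSO, 110 °C) should give the ring A 4-formyl derivative of the tetracosamethyl ether F3.
- Rhodium-catalysed Tsuji–Wilkinson decarbonylation (RhCl3·3H2O, dppp, diglyme, reflux) removes the formyl group, and the route comes back at 35.

Step 22.
- What may go wrong: incomplete cleavage of the 24 methyl ethers as partly cleaved borates precipitate, and air oxidation or irreversible adsorption of the free polyphenol during purification.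
- Fallback: a capture-and-release end game.
- From 35, the crude material from the BBr3 treatment is not purified as the free phenol but is acetylated at once (Ac2O, pyridine, rt) to the tetracosaacetate of the target F4.
- F4 can be chromatographed on silica and separated from under-cleaved material, which is resubmitted to BBr3.
- Transesterification with NaOMe (cat.) in MeOH under argon, followed by an acidic resin, then releases 36.

Further compounds
F1 | step 7 | 4-methoxy-2,6-bis[(2,2',4,4',6,6'-hexamethoxybiphenyl-3-yl)oxy]benzaldehyde | COc1cc(Oc2c(OC)cc(OC)c(-c3c(OC)cc(OC)cc3OC)c2OC)c(C=O)c(Oc2c(OC)cc(OC)c(-c3c(OC)cc(OC)cc3OC)c2OC)c1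
F2 | step 7 | 4-methoxy-2,6-bis[(2,2',4,4',6,6'-hexamethoxybiphenyl-3-yl)oxy]phenyl formate | COc1cc(Oc2c(OC)cc(OC)c(-c3c(OC)cc(OC)cc3OC)c2OC)c(OC=O)c(Oc2c(OC)cc(OC)c(-c3c(OC)cc(OC)cc3OC)c2OC)c1
F3 | step 21 | ring A 4-formyl derivative of the tetracosamethyl ether | COc1cc(Oc2c(Oc3c(OC)cc(Oc4c(Oc5c(OC)cc(OC)c(-c6c(OC)cc(OC)cc6OC)c5OC)cc(OC)cc4Oc4c(OC)cc(OC)c(-c5c(OC)cc(OC)cc5OC)c4OC)cc3OC)cc(OC)cc2Oc2c(OC)cc(OC)c(-c3c(OC)cc(OC)cc3OC)c2OC)cc(OC)c1C=O
F4 | step 22 | tetracosaacetate of the target | CC(=O)Oc1cc(OC(C)=O)cc(Oc2c(Oc3c(OC(C)=O)cc(Oc4c(Oc5c(OC(C)=O)cc(OC(C)=O)c(-c6c(OC(C)=O)cc(OC(C)=O)cc6OC(C)=O)c5OC(C)=O)cc(OC(C)=O)cc4Oc4c(OC(C)=O)cc(OC(C)=O)c(-c5c(OC(C)=O)cc(OC(C)=O)cc5OC(C)=O)c4OC(C)=O)cc3OC(C)=O)cc(OC(C)=O)cc2Oc2c(OC(C)=O)cc(OC(C)=O)c(-c3c(OC(C)=O)cc(OC(C)=O)cc3OC(C)=O)c2OC(C)=O)c1
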